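A direct plan would build ring A first, as the acetophenone 1-[4-(benzyloxy)-2-hydroxy-3,6-dimethoxyphenyl]ethan-1-one A2 from methyl gallate A1, join it by a Claisen–Schmidt condensation to 3,5-bis(benzyloxy)-4-methoxybenzaldehyde A3, close ring C of the chalcone A4 oxidatively to the tri-O-benzyl flavone A5 and debenzylate. Its weakest points would be:
- The run-up to A2: about nine linear steps (alkylations, ester to alcohol to aldehyde, Dakin oxidation, hydrogenolysis, Hoesch acylation) that only move oxygen atoms around one benzene ring and make a single C–C bond.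
- The two "one-equivalent" alkylations (mono-O-methylation of A1 at O4, mono-benzylation of the resorcinol ketone): each is a statistical competition placed early in a long linear sequence.
- The late closure of ring C: a slow aldol on a doubly ortho-substituted, chelated ketone, then a hot oxidative cyclisation of an electron-rich chalcone in which ring halogenation, aurone formation and loss of the peri 5-O-methyl group would compete.

**Retrosynthetic overview**
- Ring A would be built last. Its para pair O5/O8, with O7 next to C8 and H at C6, is the pattern that a 4-hydroxycyclobutenone ring expansion delivers, so C5–C8 would come from a squaric acid monoester and C4a/C8a from the C5=C6 edge of a 2-aryl-4H-pyran-4-one.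
- Key disconnections: C4a–C5 (6π electrocyclisation of a dienylketene) and C8–C8a (addition of the C6-metalated pyranone to the semisquarate carbonyl). The pyranone itself would come from the ring-B acid and 4-methoxybut-3-en-2-one.
- Ring order: B (bought), then C (pyranone), then A (ring expansion); the direct plan closes C last onto a finished A.
- The four ring-A oxygens would arrive already differentiated: O1 from the pyranone, 7-OBn from the squarate ester, and 5-OH/8-OH as the hydroquinone pair that both become OMe. The redox run-up, the statistical alkylations and the oxidative chalcone closure therefore do not arise.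

Key step: step 7

Remark on the chemistry: TMP stands for 2,2,6,6-tetramethylpiperidide; the carbinol of step 6 is racemic, which is immaterial because its stereocentre becomes an aromatic carbon in step 7.

Step 1
Reactants: 1 methyl 3,5-dihydroxy-4-methoxybenzoate
Product: 2 methyl 4-methoxy-3,5-bis(methoxymethoxy)benzoate
Conditions: MOMCl (2.6 equiv), iPr2NEt (3 equiv), CH2Cl2, 0 °C to rt
Reagents that add atoms: chloromethyl methyl ether, COCCl
Why: Williamson-type O-alkylation of both phenols with the reactive α-chloro ether gives the bis-acetal, which is inert to every base used later and is removed by dilute acid in the last pot.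

Step 2
Reactants: 2 methyl 4-methoxy-3,5-bis(methoxymethoxy)benzoate
Product: 3 4-methoxy-3,5-bis(methoxymethoxy)benzoic acid
Conditions: LiOH·H2O (3 equiv), THF/MeOH/H2O, rt; then 1 M HCl to pH 4, 0 °C
Reagents that add atoms: lithium hydroxide, [Li+].[OH-]
Why: Saponification of the unhindered methyl benzoate should be clean, since MOM acetals are stable to hydroxide and survive a brief cold acidification to pH 4.

Step 3
Reactants: 3 4-methoxy-3,5-bis(methoxymethoxy)benzoic acid; 4 (E)-4-methoxybut-3-en-2-one
Product: 8 2-[4-methoxy-3,5-bis(methoxymethoxy)phenyl]-4H-pyran-4-one, via acyl imidazolide 5 (not isolated), via lithium dienolate 6 (not isolated), via diketone 7 (not isolated)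
Conditions: 3, CDI (1.1 equiv), THF, rt; added to 4 (3.2 equiv)/LiN(SiMe3)2 (3.3 equiv), THF, –78 to –40 °C; aq. NH4Cl; crude, PPTS (0.2 equiv), toluene, 80 °C
Reagents that add atoms: none
Why: The acyl imidazolide should C-acylate the kinetic dienolate of the methyl ketone (crossed Claisen condensation, the excess dienolate absorbing imidazole and the acidic diketone), and mild acid should then close the enol oxygen onto the β-methoxy enone by addition–elimination of methanol to give ring C as a 6-unsubstituted 4-pyranone.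

Step 4
Reactants: 9 squaric acid (3,4-dihydroxycyclobut-3-ene-1,2-dione)
Product: 10 3,4-bis(benzyloxy)cyclobut-3-ene-1,2-dione (dibenzyl squarate)
Conditions: BnOH (4 equiv), toluene, reflux, Dean–Stark
Reagents that add atoms: benzyl alcohol, OCc1ccccc1
Why: Azeotropic esterification of the strongly acidic vinylogous diacid with a primary alcohol is the standard entry to dialkyl squarates.

Step 5
Reactants: 10 3,4-bis(benzyloxy)cyclobut-3-ene-1,2-dione
Product: 12 3-(benzyloxy)cyclobut-3-ene-1,2-dione, via hydroxycyclobutenone 11 (not isolated)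
Conditions: LiAlH(OtBu)3 (1.05 equiv), THF, –78 to –20 °C; then 6 M aq. HCl, CH2Cl2, 0 °C to rt
Reagents that add atoms: water, O
Why: One hydride from the mild, bulky LiAlH(OtBu)3 should add 1,2 to one of the two equivalent carbonyls, after which acid ionises the allylic carbinol, water adds at the benzyloxy-stabilised terminus and the hemiketal collapses with loss of benzyl alcohol (the established reduction–rearrangement of a dialkyl squarate to a semisquarate).

Step 6
Reactants: 8 2-[4-methoxy-3,5-bis(methoxymethoxy)phenyl]-4H-pyran-4-one; 12 3-(benzyloxy)cyclobut-3-ene-1,2-dione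
Product: 14 3-(benzyloxy)-4-hydroxy-4-{6-[4-methoxy-3,5-bis(methoxymethoxy)phenyl]-4-oxo-4H-pyran-2-yl}cyclobut-2-en-1-one (racemic), via pyranonylzinc chloride 13 (not isolated)
Conditions: 8, TMPZnCl·LiCl (1.2 equiv), THF, 25 °C; then MgCl2 (1.2 equiv), 12 (1.3 equiv), –30 to 0 °C; aq. NH4Cl
Reagents that add atoms: none
Why: Proposed new method: TMPZnCl·LiCl should remove the only O–CH= proton of 8 (C6–H, the most acidic site when no Lewis acid directs the base to the carbonyl side), as amide-zinc bases do at the corresponding C2 position of chromones, and the heteroarylzinc chloride, activated by MgCl2 as in MgCl2-accelerated additions of arylzinc reagents to carbonyl compounds, should add 1,2 to the non-vinylogous-ester carbonyl of 12 (the one next to the benzyloxy-bearing carbon), which is the carbonyl that aryl- and alkynyllithium reagents attack in 3-alkoxycyclobutenediones; this forms the future C8–C8a bond and a racemic carbinol centre that is erased in step 7.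

Step 7
Reactants: 14 3-(benzyloxy)-4-hydroxy-4-{6-[4-methoxy-3,5-bis(methoxymethoxy)phenyl]-4-oxo-4H-pyran-2-yl}cyclobut-2-en-1-one
Product: 17 7-(benzyloxy)-5,8-dihydroxy-2-[4-methoxy-3,5-bis(methoxymethoxy)phenyl]-4H-chromen-4-one, via dienylketene 15 (not isolated), via dienone 16 (not isolated)
Conditions: p-xylene (0.02 M, degassed), 138 °C, argon
Reagents that add atoms: none
Why: Heating should open the cyclobutenone by conrotatory 4π electrocyclic ring opening, in which the donor hydroxyl rotates outward and so places the pyranonyl group cis to the new ketene in dienylketene 15. Ring A then closes by a thermal 6π (disrotatory) electrocyclisation that forms the C4a–C5 bond between the ketene carbon and C5 of the pyranone, giving dienone 16, and a proton shift aromatises it to the hydroquinone. The closest known reaction type is the Moore rearrangement of 4-aryl-, 4-heteroaryl- and 4-alkenyl-4-hydroxycyclobutenones to annulated hydroquinones. No stereocentre remains, because the racemic carbinol centre of 14 and the transient C4a centre of 16 both become aromatic carbons. The step needs the hydroxyl-outward torquoselectivity, which the strong donor at the carbinol carbon secures, and it has only one site to close on because the other neighbour of the pyranone carbon is the ring oxygen; the 5-OH/6-H/7-OBn/8-OH pattern is already fixed by the regiochemistry of step 6. The ketene carbon ends as the 5-OH, hydrogen-bonded to the C4 carbonyl, which should favour the final tautomerisation.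

Step 8
Reactants: 17 7-(benzyloxy)-5,8-dihydroxy-2-[4-methoxy-3,5-bis(methoxymethoxy)phenyl]-4H-chromen-4-one
Product: 18 7-(benzyloxy)-5,8-dimethoxy-2-[4-methoxy-3,5-bis(methoxymethoxy)phenyl]-4H-chromen-4-one
Conditions: MeI (5 equiv), K2CO3 (4 equiv), DMF (degassed), 45 °C, argon
Reagents that add atoms: iodomethane, CI
Why: Double Williamson O-methylation under exclusion of air should take the 8-OH readily and the chelated 5-OH with excess MeI in warm DMF, and no regiochemical choice arises because O7 is already a benzyl ether.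

Step 9
Reactants: 18 7-(benzyloxy)-5,8-dimethoxy-2-[4-methoxy-3,5-bis(methoxymethoxy)phenyl]-4H-chromen-4-one
Product: 20 2-(3,5-dihydroxy-4-methoxyphenyl)-7-hydroxy-5,8-dimethoxy-4H-chromen-4-one, via phenol 19 (not isolated)
Conditions: H2 (1 atm), 10% Pd/C, THF/MeOH, rt; filter; then 3 M aq. HCl, MeOH, 50 °C
Reagents that add atoms: none
Why: Hydrogenolysis should cleave the benzyl ether at 1 atm without reducing the chromone C2=C3 bond, and dilute methanolic HCl should then transacetalise both MOM groups while leaving the three methyl ethers, including the peri 5-OMe, untouched, to give the achiral target.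

**Compound list**
1 | methyl 3,5-dihydroxy-4-methoxybenzoate | COC(=O)c1cc(O)c(OC)c(O)c1 | starting material
2 | methyl 4-methoxy-3,5-bis(methoxymethoxy)benzoate | COCOc1cc(C(=O)OC)cc(OCOC)c1OC | intermediate
3 | 4-methoxy-3,5-bis(methoxymethoxy)benzoic acid | COCOc1cc(C(=O)O)cc(OCOC)c1OC | intermediate
4 | (E)-4-methoxybut-3-en-2-one | CO/C=C/C(C)=O | starting material
5 | (1H-imidazol-1-yl)[4-methoxy-3,5-bis(methoxymethoxy)phenyl]methanone (not isolated) | COCOc1cc(C(=O)n2ccnc2)cc(OCOC)c1OC | intermediate
6 | lithium (E)-4-methoxybuta-1,3-dien-2-olate (not isolated) | [Li+].[O-]C(=C)/C=C/OC | intermediate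
7 | (E)-5-methoxy-1-[4-methoxy-3,5-bis(methoxymethoxy)phenyl]pent-4-ene-1,3-dione (not isolated) | CO/C=C/C(=O)CC(=O)c1cc(OCOC)c(OC)c(OCOC)c1 | intermediate
8 | 2-[4-methoxy-3,5-bis(methoxymethoxy)phenyl]-4H-pyran-4-one | COCOc1cc(-c2cc(=O)cco2)cc(OCOC)c1OC | intermediate
9 | squaric acid (3,4-dihydroxycyclobut-3-ene-1,2-dione) | O=C1C(=O)C(O)=C1O | starting material
10 | 3,4-bis(benzyloxy)cyclobut-3-ene-1,2-dione | O=C1C(=O)C(OCc2ccccc2)=C1OCc1ccccc1 | intermediate
11 | 2,3-bis(benzyloxy)-4-hydroxycyclobut-2-en-1-one, racemic (not isolated) | O=C1C(OCc2ccccc2)=C(OCc2ccccc2)C1O | intermediate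
12 | 3-(benzyloxy)cyclobut-3-ene-1,2-dione | O=C1C=C(OCc2ccccc2)C1=O | intermediate
13 | chlorido{6-[4-methoxy-3,5-bis(methoxymethoxy)phenyl]-4-oxo-4H-pyran-2-yl}zinc, LiCl complex (not isolated) | Cl[Zn]c1cc(=O)cc(-c2cc(OCOC)c(OC)c(OCOC)c2)o1 | intermediate
14 | 3-(benzyloxy)-4-hydroxy-4-{6-[4-methoxy-3,5-bis(methoxymethoxy)phenyl]-4-oxo-4H-pyran-2-yl}cyclobut-2-en-1-one, racemic | O=C1C=C(OCc2ccccc2)C1(O)c1cc(=O)cc(-c2cc(OCOC)c(OC)c(OCOC)c2)o1 | intermediate
15 | (Z)-3-(benzyloxy)-4-hydroxy-4-{6-[4-methoxy-3,5-bis(methoxymethoxy)phenyl]-4-oxo-4H-pyran-2-yl}buta-1,3-dien-1-one (not isolated) | O=C=C/C(OCc1ccccc1)=C(/O)c1cc(=O)cc(-c2cc(OCOC)c(OC)c(OCOC)c2)o1 | intermediate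
16 | 7-(benzyloxy)-8-hydroxy-2-[4-methoxy-3,5-bis(methoxymethoxy)phenyl]-4aH-chromene-4,5-dione, racemic (not isolated) | O=C1C=C(OCc2ccccc2)C(O)=C2OC(c3cc(OCOC)c(OC)c(OCOC)c3)=CC(=O)C12 | intermediate
17 | 7-(benzyloxy)-5,8-dihydroxy-2-[4-methoxy-3,5-bis(methoxymethoxy)phenyl]-4H-chromen-4-one | O=c1cc(-c2cc(OCOC)c(OC)c(OCOC)c2)oc2c(O)c(OCc3ccccc3)cc(O)c12 | intermediate
18 | 7-(benzyloxy)-5,8-dimethoxy-2-[4-methoxy-3,5-bis(methoxymethoxy)phenyl]-4H-chromen-4-one | COc1cc(OCc2ccccc2)c(OC)c2oc(-c3cc(OCOC)c(OC)c(OCOC)c3)cc(=O)c12 | intermediate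
19 | 7-hydroxy-5,8-dimethoxy-2-[4-methoxy-3,5-bis(methoxymethoxy)phenyl]-4H-chromen-4-one (not isolated) | COc1cc(O)c(OC)c2oc(-c3cc(OCOC)c(OC)c(OCOC)c3)cc(=O)c12 | intermediate
20 | 2-(3,5-dihydroxy-4-methoxyphenyl)-7-hydroxy-5,8-dimethoxy-4H-chromen-4-one | COc1c(O)cc(-c2cc(=O)c3c(OC)cc(O)c(OC)c3o2)cc1O | target

**Totals and risks**
Total step count: 9. Longest linear sequence: 7 steps (1, 2, 3, 6, 7, 8, 9); steps 4 and 5 form the short second branch.

Steps most likely to fail (in the fallbacks, aryl = 4-methoxy-3,5-bis(methoxymethoxy)phenyl):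

1. Step 6 (fragment union, proposed new method). The zincation could go to C3/C5 instead of C6. The arylzinc could also be too weak a nucleophile, add to the vinylogous-ester carbonyl (which would give the 6-benzyloxy isomer after ring expansion), or displace benzyloxide by addition–elimination. The fallback uses known chemistry and gives up the ring expansion. It sets out from acid 3:
   - Activation with CDI and C-acylation of potassium ethyl malonate (MgCl2, Et3N, decarboxylation on work-up) would give ethyl 3-aryl-3-oxopropanoate F1.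
   - A Mentzer pyrone synthesis with phloroglucinol (neat, 240 °C, microwave) would give 5,7-dihydroxy-2-aryl-4H-chromen-4-one F2.
   - Selective benzylation of the non-chelated 7-OH (BnBr, K2CO3, acetone) would give 7-(benzyloxy)-5-hydroxy-2-aryl-4H-chromen-4-one F3.
   - Methylation of the chelated 5-OH (MeI, K2CO3, DMF) would give 7-(benzyloxy)-5-methoxy-2-aryl-4H-chromen-4-one F4.
   - Bromination at C8 (NBS, DMF, 0 °C) would give 7-(benzyloxy)-8-bromo-5-methoxy-2-aryl-4H-chromen-4-one F5.
   - An Ullmann-type methoxylation (NaOMe, CuBr, DMF/MeOH, 110 °C) would return to the route at 18.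

2. Step 7 (key ring expansion). The dienylketene could be trapped by its own hydroxyl (lactonisation to a butenolide), or the electrocyclisation onto the weakly aromatic pyranone edge could be slower than decomposition; the free hydroquinone is also prone to air oxidation. The fallback sets out from 14:
   - O-methylation of the tertiary carbinol (MeI, Ag2O, MeCN, rt) would give 3-(benzyloxy)-4-methoxy-4-(6-aryl-4-oxo-4H-pyran-2-yl)cyclobut-2-en-1-one F6.
   - Its ring expansion (p-xylene, 138 °C) cannot lactonise and would give directly the air-stable p-methoxyphenol 7-(benzyloxy)-5-hydroxy-8-methoxy-2-aryl-4H-chromen-4-one F7.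
   - Methylation of the chelated 5-OH (MeI, K2CO3, DMF, 45 °C) would return to the route at 18.

3. Step 3 (pyranone assembly). O-acylation or self-condensation of the sensitive dienolate, or partial loss of MOM groups during the acid-induced ring closure, could erode the step. The fallback sets out from 3:
   - The acyl imidazolide and the lithium enolate of acetone (LiN(SiMe3)2, THF, –78 °C) would give 1-arylbutane-1,3-dione F8.
   - Its dianion (LiN(iPr)2, 2.2 equiv) would be formylated at the terminal methyl group with ethyl formate to 5-aryl-3,5-dioxopentanal F9.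
   - Cyclodehydration (PPTS, toluene, 80 °C) would return to the route at 8.

**Further compounds**
F1 | step 6 | ethyl 3-[4-methoxy-3,5-bis(methoxymethoxy)phenyl]-3-oxopropanoate | CCOC(=O)CC(=O)c1cc(OCOC)c(OC)c(OCOC)c1
F2 | step 6 | 5,7-dihydroxy-2-[4-methoxy-3,5-bis(methoxymethoxy)phenyl]-4H-chromen-4-one | O=c1cc(-c2cc(OCOC)c(OC)c(OCOC)c2)oc2cc(O)cc(O)c12
F3 | step 6 | 7-(benzyloxy)-5-hydroxy-2-[4-methoxy-3,5-bis(methoxymethoxy)phenyl]-4H-chromen-4-one | O=c1cc(-c2cc(OCOC)c(OC)c(OCOC)c2)oc2cc(OCc3ccccc3)cc(O)c12
F4 | step 6 | 7-(benzyloxy)-5-methoxy-2-[4-methoxy-3,5-bis(methoxymethoxy)phenyl]-4H-chromen-4-one | COc1cc(OCc2ccccc2)cc2oc(-c3cc(OCOC)c(OC)c(OCOC)c3)cc(=O)c12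
F5 | step 6 | 7-(benzyloxy)-8-bromo-5-methoxy-2-[4-methoxy-3,5-bis(methoxymethoxy)phenyl]-4H-chromen-4-one | COc1cc(OCc2ccccc2)c(Br)c2oc(-c3cc(OCOC)c(OC)c(OCOC)c3)cc(=O)c12
F6 | step 7 | 3-(benzyloxy)-4-methoxy-4-{6-[4-methoxy-3,5-bis(methoxymethoxy)phenyl]-4-oxo-4H-pyran-2-yl}cyclobut-2-en-1-one, racemic | COC1(c2cc(=O)cc(-c3cc(OCOC)c(OC)c(OCOC)c3)o2)C(OCc2ccccc2)=CC1=O
F7 | step 7 | 7-(benzyloxy)-5-hydroxy-8-methoxy-2-[4-methoxy-3,5-bis(methoxymethoxy)phenyl]-4H-chromen-4-one | COc1c(OCc2ccccc2)cc(O)c2c(=O)cc(-c3cc(OCOC)c(OC)c(OCOC)c3)oc12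
F8 | step 3 | 1-[4-methoxy-3,5-bis(methoxymethoxy)phenyl]butane-1,3-dione | CC(=O)CC(=O)c1cc(OCOC)c(OC)c(OCOC)c1
F9 | step 3 | 5-[4-methoxy-3,5-bis(methoxymethoxy)phenyl]-3,5-dioxopentanal | O=CCC(=O)CC(=O)c1cc(OCOC)c(OC)c(OCOC)c1
A1 | direct plan | methyl gallate (methyl 3,4,5-trihydroxybenzoate) | COC(=O)c1cc(O)c(O)c(O)c1
A2 | direct plan | 1-[4-(benzyloxy)-2-hydroxy-3,6-dimethoxyphenyl]ethan-1-one | CC(=O)c1c(O)c(OC)c(OCc2ccccc2)cc1OC
A3 | direct plan | 3,5-bis(benzyloxy)-4-methoxybenzaldehyde | O=Cc1cc(OCc2ccccc2)c(OC)c(OCc2ccccc2)c1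
A4 | direct plan | (E)-1-[4-(benzyloxy)-2-hydroxy-3,6-dimethoxyphenyl]-3-[3,5-bis(benzyloxy)-4-methoxyphenyl]prop-2-en-1-one | O=C(/C=C/c1cc(OCc2ccccc2)c(OC)c(OCc2ccccc2)c1)c1c(O)c(OC)c(OCc2ccccc2)cc1OC
A5 | direct plan | 7-(benzyloxy)-2-[3,5-bis(benzyloxy)-4-methoxyphenyl]-5,8-dimethoxy-4H-chromen-4-one | COc1cc(OCc2ccccc2)c(OC)c2oc(-c3cc(OCc4ccccc4)c(OC)c(OCc4ccccc4)c3)cc(=O)c12
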